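Conventions: atoms are numbered as in the target. C1 is the stereocentre, C2 the ring methylene that leads to C3=C4 (carboxyl on C4), then C5 to C14 round the ring; C15 is the side-chain carbon on C1. TBDPS = tert-butyldiphenylsilyl, IDPi = imidodiphosphorimidate, dppp = 1,3-bis(diphenylphosphino)propane, TEMPO = 2,2,6,6-tetramethylpiperidin-1-oxyl.

## The problem

Compound 31 is a C25 isoprenoid built on a 14-membered carbocycle with one stereocentre, C1 (R), which carries a 6-methylhepta-1,5-dien-2-yl side chain. No rings have to be joined: the task is to assemble a 25-carbon head-to-tail chain with four trisubstituted alkenes of fixed geometry and then to close a fourteen-carbon ring from a flexible chain. The ring alkenes are C3=C4 (carboxyl cis to C2, so C2 and C5 are trans), C7=C8 (E) and C11=C12 (Z); the Z unit needs its own source of geometry. C1 is the only stereocentre, so nothing can relay to it. It must be set by a reagent or catalyst at a carbon flanked by two methylenes and an alkene, with no heteroatom to hold an auxiliary. The five alkenes in 1,5-relationships are sensitive to Brønsted acid (cation–olefin cyclization, alkene migration) and to unselective oxidants, and the C3=C4 acid has an angelate-like geometry that can isomerize at the aldehyde or acid stage. The enabling feature is that the C1–C2 bond together with the C15 methylene is what forms when C2 of a C2–C3–C4 allyl cation at the head of a geranylfarnesyl-type chain is captured by its fourth alkene (C1=C15) and a group is lost from the carbon on C15. One bond formation can therefore close the ring, create C1 and lay down the exocyclic methylene.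

## Retrosynthesis

**31 to 28 (no skeletal bond cut).** The acid is traced through enal 30 and alcohol 29 to silyl ether 28. An acyl group on C4 would destabilize a C2–C3–C4 allyl cation, so the carboxyl carbon must pass the ring closure at the alcohol oxidation level. A TBDPS ether is preferred to a smaller silyl ether because its oxygen is less basic and more shielded. It should therefore resist silyl transfer and be slower to attack C2, which would give a 2,5-dihydrofuran. The forward steps must oxidize one primary allylic alcohol in a polyene without moving the C3=C4 geometry.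

**28 to 26 (C1–C2, the ring-forming cut).** Cutting C1–C2 opens the ring to acyclic phosphate 26 and removes the only stereocentre. Cuts at C14–C1 or C2–C3 would not create C1 and the methylene together. Ionization of the allylic phosphate gives cation 27. A CH2SiMe3 group on C15 makes C1=C15 the most nucleophilic alkene, fixes where the new alkene ends up, and releases the silylium ion that can ionize the next phosphate. The forward reaction must achieve 14-membered closure over oligomerization, attack at C2 and not C4, and facial control at C1 by a chiral counteranion.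

**26 to 11 and 21 (C9–C10).** Phosphate 26 comes from alcohol 25, which comes from hydroxy sulfone 24 and sulfone ester 23 by removal of the sulfonyl group and ester reduction. Compound 23 is cut at the C9–C10 allyl–allyl bond into sulfone 11 (14 carbons) and bromide 21 (10 carbons). This cut divides the chain near its middle. A cut at C13–C14 would need a halide next to the allylsilane, which is prone to 1,4-elimination. A cut at C5–C6 would need a 2-(halomethyl)but-2-ene-1,4-diol head with two differentiated oxygens. The forward alkylation must occur at the sulfonyl-bearing carbon and keep the 11Z geometry, and the later hydride displacement must deliver hydrogen to C10.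

**21 to 15 and 1 (C4–C5).** Bromide 21 comes from alcohol 20 and ester 19 by allylic oxidation of the E-methyl on C8. Ester 19 is cut at C4–C5 into ynoate 15 and homoprenyl bromide 1. Syn carbocupration of the ynoate fixes the C3=C4 geometry and gives the two oxygenated carbons on that alkene different oxidation levels from the start. A butenolide-based head would leave two primary allylic alcohols that are hard to tell apart. Ynoate 15 is two routine steps from propargyl alcohol 12 via 13.

**11 to 7, 2 and 8 (C1–C14 and C15–CH2Si).** The allylsilane is cut on both sides of the C1=C15 alkene: silylmethyl Grignard reagent 8 adds to alkyne 2, and the alkenylcopper is alkylated by iodide 7. Syn addition puts C14 cis to CH2SiMe3, so a single geometric isomer enters the cyclization. An olefination of a C1 aldehyde with two different alkyl groups on C15 would not be stereoselective. Alkyne 2 comes from bromide 1 in one step.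

**7 to 3.** Iodo sulfone 7 is traced through hydroxy sulfone 6, chloro alcohol 5 and diol 4 to lactone 3. The C11=C12 alkene lies cis in the six-membered ring, so the Z geometry is taken from the starting material. The two hydroxyls of 4 are told apart by the allylic selectivity of the Corey–Kim chlorination, without a protecting group.

## Roads not taken

**Alternative 1:** The open chain is cut at C12–C13 and C10–C11, on either side of the Z alkene. The alkylcopper from bromide A2 (which already carries C1) would add syn across propyne A3, and the Z-alkenylcopper would be alkylated by iodide A4 to give A1. The hardest alkene geometry is then set by mechanism, three pieces join in one flask, and C1 comes from established auxiliary chemistry. In certainty of configuration this road is better than the chosen plan. Its weakness is that the step closes no ring and sets no stereocentre. A1 still needs a separate macrocyclization across C3–C5 that must also deliver the less stable enoate geometry, plus two protecting-group removals and several oxidation-level changes. The chosen plan takes the Z alkene from a ring and spends its unproven step on ring, stereocentre and methylene at once. What it sets against the firmer stereochemistry of this road is step economy and a key step that does three jobs.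

**Alternative 2:** The ring is cut at C6–C7. Under cathodic nickel catalysis the N-(acyloxy)phthalimide A6 would lose CO2 to a primary C6 radical that couples with the alkenylnickel from its C7 iodide, giving methyl ester A5. The carboxyl is already at the right oxidation level, so the endgame is one hydrolysis. The alkenyl iodide geometry is retained, the conditions are mild toward the polyene, and C1 is fixed beforehand. In these respects it is as good as or better than the chosen plan. Against it, a 14-membered radical cross-coupling must compete at high dilution with reduction and dimerization of the radical. A6 must also carry C1, an E-alkenyl iodide, the Z alkene, the enoate and the redox-active ester, which makes the linear sequence long, and hydrolysis of the hindered angelate-type ester risks isomerization. The chosen plan is shorter and forms C1 in the ring-closing event, at the price of relying on catalyst control.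

**Alternative 3:** The C14–C1 bond is cut by a [3,3] shift. The 18-membered allylic lactone A8, as its chiral boron ketene acetal, would contract to carbocycle A7 with creation of C1 and the methylene. Ring formation is moved to a macrolactonization, which is more reliable than a cationic macrocyclization, and the C–C bond forms inside a ring through an ordered transition state. Here this road is stronger than the chosen plan. Its costs are a surplus carboxyl and a second stereocentre at C14 that must be removed by decarboxylation at an unactivated secondary carbon. Ketene acetal geometry and chair or boat preference inside an 18-membered ring are also uncertain, and the longer precursor adds steps. The chosen plan makes the same stereocentre and methylene with no atom to remove afterwards.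

Key step: step 16

Assumptions: lactone 3 is taken to be purchasable. The sense of induction in step 16 cannot be predicted, so both enantiomers of the acid catalyst are to be screened for the one that gives (1R)-28.

## Route

Step 1
Reactants: 1 5-bromo-2-methylpent-2-ene
Product: 2 6-methylhept-5-en-1-yne
Conditions: LiC≡CH·H2NCH2CH2NH2, DMSO, 10 °C to rt
Reagents that add atoms: lithium acetylide–ethylenediamine complex, [Li+].[C-]#C.NCCN
Why: SN2 alkylation of an acetylide by a primary bromide in DMSO; the ethylenediamine complex is a mild acetylide source, which should keep E2 loss of HBr minor.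

Step 2
Reactants: 3 4-methyl-5,6-dihydro-2H-pyran-2-one
Product: 4 (2Z)-3-methylpent-2-ene-1,5-diol
Conditions: i-Bu2AlH, CH2Cl2, −78 to 0 °C; aq. potassium sodium tartrate
Reagents that add atoms: none
Why: 1,2-reduction of the unsaturated lactone opens the ring to the diol; the alkene was cis in the six-membered ring, so the Z geometry of C11=C12 is inherited.

Step 3
Reactants: 4 (2Z)-3-methylpent-2-ene-1,5-diol
Product: 5 (3Z)-5-chloro-3-methylpent-3-en-1-ol
Conditions: NCS, Me2S, CH2Cl2, −20 to 0 °C
Reagents that add atoms: N-chlorosuccinimide, O=C1CCC(=O)N1Cl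
Why: Corey–Kim chlorination: both hydroxyls form alkoxysulfonium salts, but only the allylic one is displaced by chloride at 0 °C and the other returns as the alcohol on work-up. SN2 at the primary carbon leaves the Z alkene untouched.

Step 4
Reactants: 5 (3Z)-5-chloro-3-methylpent-3-en-1-ol
Product: 6 (3Z)-3-methyl-5-(phenylsulfonyl)pent-3-en-1-ol
Conditions: NaSO2Ph, DMF, rt
Reagents that add atoms: sodium benzenesulfinate, [Na+].[O-]S(=O)c1ccccc1
Why: S-alkylation of the sulfinate by the allylic chloride (SN2) gives the sulfone; no base strong enough to close the chloro alcohol to a dihydropyran is present.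

Step 5
Reactants: 6 (3Z)-3-methyl-5-(phenylsulfonyl)pent-3-en-1-ol
Product: 7 {[(2Z)-5-iodo-3-methylpent-2-en-1-yl]sulfonyl}benzene
Conditions: I2, PPh3, imidazole, CH2Cl2, 0 °C to rt
Reagents that add atoms: iodine, II
Why: Appel-type iodination of a primary alcohol through the alkoxyphosphonium salt; the sulfone and the alkene are inert.

Step 6
Reactants: 8 (trimethylsilyl)methylmagnesium chloride; 2 6-methylhept-5-en-1-yne; 7 {[(2Z)-5-iodo-3-methylpent-2-en-1-yl]sulfonyl}benzene
Product: 11 {[(2Z,6Z)-3,11-dimethyl-7-[(trimethylsilyl)methyl]dodeca-2,6,10-trien-1-yl]sulfonyl}benzene, via (trimethylsilyl)methylcopper 9 (not isolated), via alkenylcopper 10 (not isolated)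
Conditions: Me3SiCH2MgCl, CuBr·SMe2, Et2O/Me2S, −40 °C; 2, −25 °C; then 7, HMPA, P(OEt)3, THF, −30 °C to rt
Reagents that add atoms: none
Why: Normant carbocupration: the α-silyl organocopper adds syn across the 1-alkyne with copper on the terminal carbon, and the alkenylcopper (used in excess) is alkylated by the primary iodide with retention, so C14 ends up cis to CH2SiMe3. Organocopper reagents add to 1-alkynes instead of deprotonating them, which is the reason to expect the sulfone methylene to survive.

Step 7
Reactants: 12 prop-2-yn-1-ol
Product: 13 tert-butyl(diphenyl)(prop-2-yn-1-yloxy)silane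
Conditions: t-BuPh2SiCl, imidazole, CH2Cl2, 0 °C to rt
Reagents that add atoms: tert-butyl(chloro)diphenylsilane, CC(C)(C)[Si](Cl)(c1ccccc1)c1ccccc1
Why: Standard silylation of a primary alcohol.

Step 8
Reactants: 13 tert-butyl(diphenyl)(prop-2-yn-1-yloxy)silane
Product: 15 methyl 4-[(tert-butyldiphenylsilyl)oxy]but-2-ynoate, via lithium alkynide 14 (not isolated)
Conditions: n-BuLi, THF, −78 °C; ClCO2Me, −78 to 0 °C
Reagents that add atoms: methyl chloroformate, COC(=O)Cl
Why: Deprotonation of the terminal alkyne and C-acylation of the alkynide by the chloroformate.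

Step 9
Reactants: 1 5-bromo-2-methylpent-2-ene; 15 methyl 4-[(tert-butyldiphenylsilyl)oxy]but-2-ynoate
Product: 19 methyl (2Z)-3-{[(tert-butyldiphenylsilyl)oxy]methyl}-7-methylocta-2,6-dienoate, via homoprenylmagnesium bromide 16 (not isolated), via homoprenylcopper 17 (not isolated), via cuprated enoate 18 (not isolated)
Conditions: Mg, THF, rt; CuBr·SMe2, THF, −78 °C; 15, −78 °C; aq. NH4Cl, −78 °C
Reagents that add atoms: none
Why: Syn conjugate carbocupration of an ynoate at −78 °C with cold protonation delivers the chain and hydrogen cis. The silyloxymethyl group therefore ends up cis to the ester, which is the C3=C4 geometry of the target, and the two oxygenated carbons on this alkene differ in oxidation level from the start.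

Step 10
Reactants: 19 methyl (2Z)-3-{[(tert-butyldiphenylsilyl)oxy]methyl}-7-methylocta-2,6-dienoate
Product: 20 methyl (2Z,6E)-3-{[(tert-butyldiphenylsilyl)oxy]methyl}-8-hydroxy-7-methylocta-2,6-dienoate
Conditions: SeO2 (cat.), t-BuOOH, salicylic acid (cat.), CH2Cl2, 0 °C to rt
Reagents that add atoms: selenium dioxide, O=[Se]=O (oxygen donor, catalytic); tert-butyl hydroperoxide, CC(C)(C)OO (regenerates it)
Why: Sharpless SeO2/t-BuOOH allylic oxidation (ene reaction, then [2,3] shift) hydroxylates the E-methyl of the electron-rich trisubstituted alkene; the enoate alkene is too electron-poor to react. The reaction is to be stopped at partial conversion to limit enal formation.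

Step 11
Reactants: 20 methyl (2Z,6E)-3-{[(tert-butyldiphenylsilyl)oxy]methyl}-8-hydroxy-7-methylocta-2,6-dienoate
Product: 21 methyl (2Z,6E)-8-bromo-3-{[(tert-butyldiphenylsilyl)oxy]methyl}-7-methylocta-2,6-dienoate
Conditions: CBr4, PPh3, CH2Cl2, −20 to 0 °C
Reagents that add atoms: carbon tetrabromide, BrC(Br)(Br)Br
Why: Appel bromination: SN2 displacement on the primary allylic alkoxyphosphonium salt, without allylic transposition at low temperature.

Step 12
Reactants: 11 {[(2Z,6Z)-3,11-dimethyl-7-[(trimethylsilyl)methyl]dodeca-2,6,10-trien-1-yl]sulfonyl}benzene; 21 methyl (2Z,6E)-8-bromo-3-{[(tert-butyldiphenylsilyl)oxy]methyl}-7-methylocta-2,6-dienoate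
Product: 23 methyl (2Z,6E,10Z,14Z)-3-{[(tert-butyldiphenylsilyl)oxy]methyl}-7,11,19-trimethyl-9-(phenylsulfonyl)-15-[(trimethylsilyl)methyl]icosa-2,6,10,14,18-pentaenoate (racemic at the sulfonyl carbon), via lithiated sulfone 22 (not isolated)
Conditions: n-BuLi, THF, −78 °C; 21, −78 to −40 °C
Reagents that add atoms: none
Why: Alkylation of an α-sulfonyl allyl carbanion by a primary allylic bromide at the sulfonyl-bearing carbon (SN2), the standard allyl–allyl junction of polyprenoid synthesis. At −78 °C it should be faster than addition to the enoate, and the Z-allyl anion keeps its geometry.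

Step 13
Reactants: 23 the sulfone ester from step 12
Product: 24 (2Z,6E,10Z,14Z)-3-{[(tert-butyldiphenylsilyl)oxy]methyl}-7,11,19-trimethyl-9-(phenylsulfonyl)-15-[(trimethylsilyl)methyl]icosa-2,6,10,14,18-pentaen-1-ol
Conditions: i-Bu2AlH, CH2Cl2, −78 °C; aq. potassium sodium tartrate
Reagents that add atoms: none
Why: 1,2-reduction of the enoate to the allylic alcohol; sulfone, silyl ether and allylsilane are inert.

Step 14
Reactants: 24 the hydroxy sulfone from step 13
Product: 25 (2Z,6E,10Z,14Z)-3-{[(tert-butyldiphenylsilyl)oxy]methyl}-7,11,19-trimethyl-15-[(trimethylsilyl)methyl]icosa-2,6,10,14,18-pentaen-1-ol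
Conditions: Pd(dppp)Cl2 (cat.), LiBHEt3, THF, 0 °C
Reagents that add atoms: none
Why: Palladium-catalysed hydride displacement of an allylic sulfone: zerovalent palladium ionizes the C10–S bond and hydride is delivered to the less substituted allyl terminus C10. This keeps the position and Z geometry of C11=C12, because syn–anti exchange would require palladium on the tertiary C12.

Step 15
Reactants: 25 the pentaenol from step 14
Product: 26 (2Z,6E,10Z,14Z)-3-{[(tert-butyldiphenylsilyl)oxy]methyl}-7,11,19-trimethyl-15-[(trimethylsilyl)methyl]icosa-2,6,10,14,18-pentaen-1-yl diethyl phosphate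
Conditions: ClP(O)(OEt)2, pyridine, DMAP (cat.), CH2Cl2, 0 °C
Reagents that add atoms: diethyl chlorophosphate, CCOP(=O)(Cl)OCC
Why: O-phosphorylation of a primary allylic alcohol; primary allylic diethyl phosphates of this type are isolable.

Step 16
Reactants: 26 the allylic diethyl phosphate from step 15
Product: 28 tert-butyl{[(1R,3Z,7E,11Z)-8,12-dimethyl-1-(6-methylhepta-1,5-dien-2-yl)cyclotetradeca-3,7,11-trien-4-yl]methoxy}diphenylsilane (ring locants as in the text), via allyl cation 27 (not isolated)
Conditions: confined chiral IDPi acid (5 mol%), allylSiMe3 (10 mol%), CH2Cl2/methylcyclohexane, −60 °C, 26 added slowly to 1 mM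
Reagents that add atoms: none
Why: Proposed new method: the N-silylated IDPi acid silylates the phosphoryl oxygen of 26, C2–O heterolysis gives allyl cation 27 paired with the chiral anion, C1 of the allylsilane bonds to C2, and the β-silyl cation at C15 returns Me3Si+ to the anion, which frees the exocyclic methylene and regenerates the silylium catalyst. The closest known reaction types are intermolecular Hosomi–Sakurai and SN1-type allylations under silylium catalysis with chiral counteranions, and achiral Lewis-acid cyclizations of geranylgeranyl electrophiles to 14-membered rings; a catalyst-controlled macrocyclic variant has not been shown. The ring closes in 14-membered mode, exo with respect to the allylsilane (C15 stays outside) and at the primary terminus of the allyl unit, so C3=C4 remains in the ring. C1 is the only new stereocentre and is set by the chiral anion, which must select the face of the (Z)-allylsilane that meets C2. Among four alkenes the allylsilane is by far the most nucleophilic; closure through C7=C8 would need a trans-cyclohexene and closure through C11 a strained ten-membered ring. Attack at C4 is disfavoured by the quaternary centre and twelve-membered ring it would create, and the rotational barrier of the allyl cation at −60 °C should hold the C3=C4 geometry. Slow addition to about 1 mM is meant to let ring closure outrun oligomerization, and the bulky, weakly basic TBDPS ether is there to keep the C4 oxygen from attacking C2.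

Step 17
Reactants: 28 the cyclized silyl ether from step 16
Product: 29 [(1R,3Z,7E,11Z)-8,12-dimethyl-1-(6-methylhepta-1,5-dien-2-yl)cyclotetradeca-3,7,11-trien-4-yl]methanol
Conditions: Bu4NF, THF, 0 °C to rt
Reagents that add atoms: none
Why: Fluoride cleavage of the Si–O bond; nothing else in 28 responds to fluoride.

Step 18
Reactants: 29 the ring alcohol from step 17
Product: 30 (1R,3Z,7E,11Z)-8,12-dimethyl-1-(6-methylhepta-1,5-dien-2-yl)cyclotetradeca-3,7,11-triene-4-carbaldehyde
Conditions: TEMPO (cat.), PhI(OAc)2, CH2Cl2, rt
Reagents that add atoms: none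
Why: Oxoammonium oxidation of a primary allylic alcohol to the enal, a method that leaves alkenes alone and converts Z-allylic alcohols such as nerol without Z/E isomerization. The crude aldehyde is to be taken on at once.

Step 19
Reactants: 30 the enal from step 18
Product: 31 (1R,3Z,7E,11Z)-8,12-dimethyl-1-(6-methylhepta-1,5-dien-2-yl)cyclotetradeca-3,7,11-triene-4-carboxylic acid
Conditions: NaClO2, NaH2PO4, 2-methylbut-2-ene, t-BuOH/H2O, 0 °C to rt
Reagents that add atoms: sodium chlorite, [Na+].[O-]Cl=O
Why: Pinnick oxidation of the enal to the acid; excess 2-methylbut-2-ene scavenges hypochlorous acid and so protects the polyene, and the buffered conditions should preserve the C3=C4 geometry.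

## Compound list

1 | 5-bromo-2-methylpent-2-ene | CC(C)=CCCBr | starting material
2 | 6-methylhept-5-en-1-yne | C#CCCC=C(C)C | intermediate
3 | 4-methyl-5,6-dihydro-2H-pyran-2-one | CC1=CC(=O)OCC1 | starting material
4 | (2Z)-3-methylpent-2-ene-1,5-diol | OC/C=C(/C)CCO | intermediate
5 | (3Z)-5-chloro-3-methylpent-3-en-1-ol | ClC/C=C(/C)CCO | intermediate
6 | (3Z)-3-methyl-5-(phenylsulfonyl)pent-3-en-1-ol | O=S(=O)(C/C=C(/C)CCO)c1ccccc1 | intermediate
7 | {[(2Z)-5-iodo-3-methylpent-2-en-1-yl]sulfonyl}benzene | O=S(=O)(C/C=C(/C)CCI)c1ccccc1 | intermediate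
8 | (trimethylsilyl)methylmagnesium chloride | C[Si](C)(C)C[Mg]Cl | starting material
9 | (trimethylsilyl)methylcopper | C[Si](C)(C)C[Cu] | intermediate
10 | {(1Z)-6-methyl-2-[(trimethylsilyl)methyl]hepta-1,5-dien-1-yl}copper | [Cu]/C=C(\C[Si](C)(C)C)CCC=C(C)C | intermediate
11 | {[(2Z,6Z)-3,11-dimethyl-7-[(trimethylsilyl)methyl]dodeca-2,6,10-trien-1-yl]sulfonyl}benzene | O=S(=O)(C/C=C(/C)CC/C=C(\C[Si](C)(C)C)CCC=C(C)C)c1ccccc1 | intermediate
12 | prop-2-yn-1-ol | C#CCO | starting material
13 | tert-butyl(diphenyl)(prop-2-yn-1-yloxy)silane | C#CCO[Si](c1ccccc1)(c1ccccc1)C(C)(C)C | intermediate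
14 | {3-[(tert-butyldiphenylsilyl)oxy]prop-1-yn-1-yl}lithium | [Li]C#CCO[Si](c1ccccc1)(c1ccccc1)C(C)(C)C | intermediate
15 | methyl 4-[(tert-butyldiphenylsilyl)oxy]but-2-ynoate | COC(=O)C#CCO[Si](c1ccccc1)(c1ccccc1)C(C)(C)C | intermediate
16 | (4-methylpent-3-en-1-yl)magnesium bromide | CC(C)=CCC[Mg]Br | intermediate
17 | (4-methylpent-3-en-1-yl)copper | CC(C)=CCC[Cu] | intermediate
18 | methyl 3-{[(tert-butyldiphenylsilyl)oxy]methyl}-2-cuprio-7-methylocta-2,6-dienoate, copper cis to the homoprenyl chain | COC(=O)/C([Cu])=C(\CO[Si](c1ccccc1)(c1ccccc1)C(C)(C)C)CCC=C(C)C | intermediate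
19 | methyl (2Z)-3-{[(tert-butyldiphenylsilyl)oxy]methyl}-7-methylocta-2,6-dienoate | COC(=O)/C=C(\CO[Si](c1ccccc1)(c1ccccc1)C(C)(C)C)CCC=C(C)C | intermediate
20 | methyl (2Z,6E)-3-{[(tert-butyldiphenylsilyl)oxy]methyl}-8-hydroxy-7-methylocta-2,6-dienoate | COC(=O)/C=C(\CO[Si](c1ccccc1)(c1ccccc1)C(C)(C)C)CC/C=C(\C)CO | intermediate
21 | methyl (2Z,6E)-8-bromo-3-{[(tert-butyldiphenylsilyl)oxy]methyl}-7-methylocta-2,6-dienoate | COC(=O)/C=C(\CO[Si](c1ccccc1)(c1ccccc1)C(C)(C)C)CC/C=C(\C)CBr | intermediate
22 | α-lithio derivative of sulfone 11 | O=S(=O)(C([Li])/C=C(/C)CC/C=C(\C[Si](C)(C)C)CCC=C(C)C)c1ccccc1 | intermediate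
23 | methyl (2Z,6E,10Z,14Z)-3-{[(tert-butyldiphenylsilyl)oxy]methyl}-7,11,19-trimethyl-9-(phenylsulfonyl)-15-[(trimethylsilyl)methyl]icosa-2,6,10,14,18-pentaenoate, racemic at C9 of the chain | COC(=O)/C=C(\CO[Si](c1ccccc1)(c1ccccc1)C(C)(C)C)CC/C=C(\C)CC(/C=C(/C)CC/C=C(\C[Si](C)(C)C)CCC=C(C)C)S(=O)(=O)c1ccccc1 | intermediate
24 | (2Z,6E,10Z,14Z)-3-{[(tert-butyldiphenylsilyl)oxy]methyl}-7,11,19-trimethyl-9-(phenylsulfonyl)-15-[(trimethylsilyl)methyl]icosa-2,6,10,14,18-pentaen-1-ol | OC/C=C(\CO[Si](c1ccccc1)(c1ccccc1)C(C)(C)C)CC/C=C(\C)CC(/C=C(/C)CC/C=C(\C[Si](C)(C)C)CCC=C(C)C)S(=O)(=O)c1ccccc1 | intermediate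
25 | (2Z,6E,10Z,14Z)-3-{[(tert-butyldiphenylsilyl)oxy]methyl}-7,11,19-trimethyl-15-[(trimethylsilyl)methyl]icosa-2,6,10,14,18-pentaen-1-ol | OC/C=C(\CO[Si](c1ccccc1)(c1ccccc1)C(C)(C)C)CC/C=C(\C)CC/C=C(/C)CC/C=C(\C[Si](C)(C)C)CCC=C(C)C | intermediate
26 | (2Z,6E,10Z,14Z)-3-{[(tert-butyldiphenylsilyl)oxy]methyl}-7,11,19-trimethyl-15-[(trimethylsilyl)methyl]icosa-2,6,10,14,18-pentaen-1-yl diethyl phosphate | CCOP(=O)(OCC)OC/C=C(\CO[Si](c1ccccc1)(c1ccccc1)C(C)(C)C)CC/C=C(\C)CC/C=C(/C)CC/C=C(\C[Si](C)(C)C)CCC=C(C)C | intermediate
27 | C2–C3–C4 allyl cation derived from 26 (ion pair with the chiral anion) | [CH2+]/C=C(\CO[Si](c1ccccc1)(c1ccccc1)C(C)(C)C)CC/C=C(\C)CC/C=C(/C)CC/C=C(\C[Si](C)(C)C)CCC=C(C)C | intermediate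
28 | tert-butyl{[(1R,3Z,7E,11Z)-8,12-dimethyl-1-(6-methylhepta-1,5-dien-2-yl)cyclotetradeca-3,7,11-trien-4-yl]methoxy}diphenylsilane | C=C(CCC=C(C)C)[C@H]1C/C=C(\CO[Si](c2ccccc2)(c2ccccc2)C(C)(C)C)CC/C=C(\C)CC/C=C(/C)CC1 | intermediate
29 | [(1R,3Z,7E,11Z)-8,12-dimethyl-1-(6-methylhepta-1,5-dien-2-yl)cyclotetradeca-3,7,11-trien-4-yl]methanol | C=C(CCC=C(C)C)[C@H]1C/C=C(\CO)CC/C=C(\C)CC/C=C(/C)CC1 | intermediate
30 | (1R,3Z,7E,11Z)-8,12-dimethyl-1-(6-methylhepta-1,5-dien-2-yl)cyclotetradeca-3,7,11-triene-4-carbaldehyde | C=C(CCC=C(C)C)[C@H]1C/C=C(\C=O)CC/C=C(\C)CC/C=C(/C)CC1 | intermediate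
31 | (1R,3Z,7E,11Z)-8,12-dimethyl-1-(6-methylhepta-1,5-dien-2-yl)cyclotetradeca-3,7,11-triene-4-carboxylic acid | C=C(CCC=C(C)C)[C@H]1C/C=C(\C(=O)O)CC/C=C(\C)CC/C=C(/C)CC1 | target

## Step count and least certain steps

Total step count: 19. Longest linear sequence: 13 steps (steps 2 to 6, then 12 to 19; the sequence 7 to 11, then 12 to 19 is equally long).

**Step 16 (key step, proposed new method).** The most likely failures are intermolecular capture of the cation (oligomerization), capture of C2 by the silyl ether oxygen with loss of the silyl group, poor facial selectivity at C1, and protodesilylation of the allylsilane by adventitious protic acid. The causes are that a 14-membered closure is entropically slow and that a flexible macrocyclic transition state offers the chiral anion few contacts.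
Fallback with known chemistry, from 25 back to 29:
- Alcohol 25 is oxidized (TEMPO, PhI(OAc)2) to the enal F1.
- Intramolecular Hosomi–Sakurai allylation (BF3·OEt2, CH2Cl2, −78 °C, high dilution) closes the same C1–C2 bond and gives the ring alcohol F2, with hydroxyl on C2, as racemic diastereomers.
- Acetylation gives the acetate F3.
- Hydride displacement through the allyl complex of palladium (Pd(PPh3)4, NaBH4, THF) places hydrogen on C2 and gives the racemic silyl ether F4.
- Bu4NF gives the racemic alcohol F5, from which 29 is separated by preparative chromatography on a chiral stationary phase.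
This gives up catalyst control of C1 but keeps the bond construction.

**Step 6.** The most likely failure is metalation of the acidic sulfone methylene of 7 by organometallic species, followed by ring closure onto the iodide; sluggish transfer of the silylmethyl group to the alkyne is a second risk. Fallback, from 2 and 7 back to 11: the alkenylcopper 10 is quenched with iodine to the alkenyl iodide F6. Iodide 7 is converted with Zn and LiCl in THF into the alkylzinc iodide F7, which does not deprotonate sulfones. Negishi coupling of F6 and F7 (Pd(PPh3)4, THF, rt) gives 11 with retention of the alkene geometry.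

**Step 3.** The most likely failure is loss of chemoselectivity between the two primary hydroxyls, or ring closure of the chloro alcohol to a dihydropyran on warming. Fallback, from 4 back to 7: both hydroxyls are brominated (CBr4, PPh3) to the dibromide F8. One equivalent of NaSO2Ph in DMF at 0 °C displaces only the allylic bromide to give the bromo sulfone F9. NaI in acetone then gives 7, so differentiation rests on the electrophile and not on the alcohol.

**Step 10.** The most likely failures are over-oxidation to the enal, incomplete conversion and minor oxidation at other allylic positions, which are typical of SeO2 chemistry on prenyl termini. Fallback, from 19 back to 20: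
- mCPBA epoxidizes only the electron-rich C7=C8 alkene to the epoxide F10.
- H5IO6 cleaves it to the aldehyde F11 with loss of acetone.
- The stabilized ylide Ph3P=C(CH3)CHO restores the three carbons as the E-enal F12.
- NaBH4 with CeCl3·7H2O reduces the aldehyde to 20.

## Further compounds

F1 | step 16 | (2Z,6E,10Z,14Z)-3-{[(tert-butyldiphenylsilyl)oxy]methyl}-7,11,19-trimethyl-15-[(trimethylsilyl)methyl]icosa-2,6,10,14,18-pentaenal | O=C/C=C(\CO[Si](c1ccccc1)(c1ccccc1)C(C)(C)C)CC/C=C(\C)CC/C=C(/C)CC/C=C(\C[Si](C)(C)C)CCC=C(C)C
F2 | step 16 | 14-membered ring alcohol, hydroxyl on C2, racemic diastereomers at C1 and C2 | C=C(CCC=C(C)C)C1C(O)/C=C(\CO[Si](c2ccccc2)(c2ccccc2)C(C)(C)C)CC/C=C(\C)CC/C=C(/C)CC1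
F3 | step 16 | acetate of F2 | C=C(CCC=C(C)C)C1C(OC(C)=O)/C=C(\CO[Si](c2ccccc2)(c2ccccc2)C(C)(C)C)CC/C=C(\C)CC/C=C(/C)CC1
F4 | step 16 | racemic form of silyl ether 28 | C=C(CCC=C(C)C)C1C/C=C(\CO[Si](c2ccccc2)(c2ccccc2)C(C)(C)C)CC/C=C(\C)CC/C=C(/C)CC1
F5 | step 16 | racemic form of alcohol 29 | C=C(CCC=C(C)C)C1C/C=C(\CO)CC/C=C(\C)CC/C=C(/C)CC1
F6 | step 6 | {[(1Z)-1-iodo-6-methylhepta-1,5-dien-2-yl]methyl}trimethylsilane | I/C=C(\C[Si](C)(C)C)CCC=C(C)C
F7 | step 6 | [(3Z)-3-methyl-5-(phenylsulfonyl)pent-3-en-1-yl]zinc iodide | O=S(=O)(C/C=C(/C)CC[Zn]I)c1ccccc1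
F8 | step 3 | (2Z)-1,5-dibromo-3-methylpent-2-ene | BrC/C=C(/C)CCBr
F9 | step 3 | {[(2Z)-5-bromo-3-methylpent-2-en-1-yl]sulfonyl}benzene | O=S(=O)(C/C=C(/C)CCBr)c1ccccc1
F10 | step 10 | methyl (2Z)-3-{[(tert-butyldiphenylsilyl)oxy]methyl}-5-(3,3-dimethyloxiran-2-yl)pent-2-enoate | COC(=O)/C=C(\CO[Si](c1ccccc1)(c1ccccc1)C(C)(C)C)CCC1OC1(C)C
F11 | step 10 | methyl (2Z)-3-{[(tert-butyldiphenylsilyl)oxy]methyl}-6-oxohex-2-enoate | COC(=O)/C=C(\CO[Si](c1ccccc1)(c1ccccc1)C(C)(C)C)CCC=O
F12 | step 10 | methyl (2Z,6E)-3-{[(tert-butyldiphenylsilyl)oxy]methyl}-7-methyl-8-oxoocta-2,6-dienoate | COC(=O)/C=C(\CO[Si](c1ccccc1)(c1ccccc1)C(C)(C)C)CC/C=C(\C)C=O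
A1 | alternative 1 | open chain from C3 through C1 and C14 to C5 with 7E and 11Z alkenes, silyl ether on C3, p-methoxybenzyl ether on C5 | C=C(CCC=C(C)C)[C@@H](CCO[Si](C)(C)C(C)(C)C)CC/C(C)=C\CC/C(C)=C/CCOCc1ccc(OC)cc1
A2 | alternative 1 | C13 bromide carrying the C1 stereocentre | C=C(CCC=C(C)C)[C@@H](CCO[Si](C)(C)C(C)(C)C)CCBr
A3 | alternative 1 | propyne | CC#C
A4 | alternative 1 | C10 iodide with the 7E alkene and the p-methoxybenzyl ether on C5 | ICC/C(C)=C/CCOCc1ccc(OC)cc1
A5 | alternative 2 | methyl ester of 31 | C=C(CCC=C(C)C)[C@H]1C/C=C(\C(=O)OC)CC/C=C(\C)CC/C=C(/C)CC1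
A6 | alternative 2 | open-chain N-(acyloxy)phthalimide with the C7 alkenyl iodide | I/C=C(\C)CC/C=C(/C)CC[C@@H](C(=C)CCC=C(C)C)C/C=C(\C(=O)OC)CCC(=O)ON1C(=O)c2ccccc2C1=O
A7 | alternative 3 | 14-membered carbocycle with a carboxyl on C14 | C=C(CCC=C(C)C)[C@H]1C/C=C(\CO[Si](C)(C)C(C)(C)C)CC/C=C(\C)CC/C=C(/C)C[C@H]1C(=O)O
A8 | alternative 3 | 18-membered allylic lactone, drawn with an E-configured C1=C15 alkene | O=C1OC/C(CCC=C(C)C)=C/C/C=C(\CO[Si](C)(C)C(C)(C)C)CC/C=C(\C)CC/C=C(/C)CC1
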